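## Analysis of the target

The target is the 8-O-acetate of a labdan-15-oic acid (labdane numbering is used throughout). It is a trans-fused decalin: ring A is C1–C5 plus C10, ring B is C5–C10. C4 carries a gem-dimethyl group, C10 an angular methyl, C8 a tertiary acetoxy group and a methyl (C17), and C9 the chain C11–C15 with methyl C16 on C13 and a free acid at C15.

Four stereocentres are contiguous on ring B: 10β-CH3, 5α-H (trans fusion), 9α-H (chain equatorial, β) and 8α-OAc (C17 methyl axial, syn-axial to the C10 methyl). The fifth, C13 (S), is separated from the ring by two methylenes and cannot be induced from it.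

The tertiary acetate is the sensitive group: it ionises and eliminates under acid and is slow to form, so it is made last, and the acid must be free at the end without an ester hydrolysis next to the acetate. C9 is epimerisable whenever C8 is a carbonyl.

The hard points are the two quaternary carbons C4 and C10 flanking C5, the facial control at C8, and the remote C13. The strategy rests on C5: a carbonyl at C6 makes C5 the nucleophilic α-carbon that can be joined to a C4 cation, and keeps C5 epimerisable so that the ring fusion is set by thermodynamics.

## Retrosynthetic reasoning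

**C8 (30 ⇐ 28 ⇐ 27 ⇐ 25 ⇐ 24).** The acetate is removed first, giving hydroxy acid 28, and the acid is masked as methyl ester 27. The C8 carbinol is traced to the exocyclic alkene 25, because an oxygen nucleophile reaches C8 only along the α (equatorial) direction; the β (axial) path is blocked by the C10 methyl. Adding a methyl nucleophile to ketone 24 would follow the same path and give the wrong C8 epimer. Alkene 25 comes from ketone 24 by methylenation, which must be non-basic so that C9 is not epimerised.

**C9–C11 (24 ⇐ 23 ⇐ 21 ⇐ 14 + 19).** The chain is cut at C9–C11 because C9 is α to the C8 carbonyl and the whole chain, with C13, can come from one chiral-pool piece. A direct alkylation of the C9 enolate with a primary halide was set aside: C9 is neopentyl, and the electrophile would enter from the α face, so the chain would end up axial. An aldol addition to aldehyde 19 followed by dehydration gives dienone 23; hydrogen is then the last substituent to reach C9 and arrives from the α face, which is what the target needs.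

**Side chain (19 ⇐ 18 ⇐ 17 ⇐ 15).** Half-ester 15 has two ends that differ only in ester versus acid. For the 13S series the ester end of the (R) compound must become C11 and the acid end C15. The ester is therefore reduced selectively (lactone 17), the ring reopened to hydroxy ester 18, and the alcohol oxidised to aldehyde 19.

**Carbonyl transposition (14 ⇐ 13 ⇐ 11 ⇐ 10 ⇐ 7).** The key step leaves the oxygen at C6, but it is needed at C8. Dehydrogenation to enone 10, nucleophilic epoxidation to 11, Wharton transposition to allylic alcohol 13 and oxidation give enone 14. The C6=C7 alkene that remains is useful: it blocks C7, so C9 is the only enolisable position of 14.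

**Key disconnection (7 ⇐ 5).** The C4–C5 bond is cut. Forward, protonation of the trisubstituted alkene of 5 gives the C4 tertiary cation, which is captured by C5 of the enol derivative. This makes the gem-dimethyl carbon, the hindered C4–C5 bond and ring A in one step. The enol oxygen is capped with acetyl and not with silicon, for two reasons:
- The hydrogen that ends on C3 is not in the substrate, so a full equivalent of protic acid is needed, not a trace.
- A silyl enol ether is protonated on carbon far faster than an alkene and would be lost before the cation forms; an enol acetate is no more basic than the alkene.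

The ring fusion need not be controlled in the closure, since C5 of ketone 7 is equilibrated afterwards.

**Precursor (5 ⇐ 4 ⇐ 2 + 3; 2 ⇐ 1).** The quaternary carbon C10 and the position of the enol double bond come from one operation: catalytic asymmetric conjugate addition of Grignard reagent 2 (from bromide 1) to enone 3, and O-acetylation of the regiodefined enolate 4. Enolisation of the corresponding ketone would go to the other side (C7), so the trap is essential.

## Alternatives that were turned down

**Alternative 1:** Ring A is opened at C3–C4, and C4 is traced back to a cyclobutane bond C4–C7 of a pinane-type ketone A2 that carries a (Z)-vinylsilane on C10 and the chain on C9.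
- Forward key step: an alkylaluminium chloride on the C8 carbonyl breaks the strained C4–C7 bond, and the C4 cation is captured by the silicon-bearing carbon C3 to give the 2-ene A1.
- For: the cation is made without any proton, so there is no competition between two π systems. The oxygen is already at C8, so no transposition is needed. C5 comes from the chiral pool. It is probably the shorter route, and on these points it is stronger than the chosen one.
- Against: C10 must be made by conjugate addition of a functionalised allyl-type nucleophile to a hindered β,β-disubstituted enone, with the regiochemistry and Z geometry of the allyl metal at risk. C9 must then be alkylated with an unactivated halide next to that new quaternary centre, from whichever face the bicycle dictates, with no later correction.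
- Comparison: the chosen route offers a catalytic, well-precedented construction of C10, and sets C5 and C9 late by equilibration and hydrogenation, at the price of moving the oxygen from C6 to C8.

**Alternative 2:** Ring B is cut at C5–C10 and C8–C9 into the (E)-enal A4 and the silyloxy diene A5.
- Forward key step: a cationic oxazaborolidine-catalysed Diels–Alder reaction gives cycloadduct A3.
- For: C9 and C10 are set together with transfer of the alkene geometry, the chain with C13 is in place from the start, and the route is convergent. On C9/C10 it is stronger than the chosen route.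
- Against: ring A is not made at all. C4, C5 and C1–C3 would have to be annulated onto a neopentyl aldehyde and onto C5, which in A3 is an unactivated methylene (the C7 oxygen activates C6 and C8, not C5). The C7 oxygen is also misplaced for the C8 carbinol, and a β-alkyl α-methyl enal is a sluggish dienophile.
- Comparison: the step count after the key step would be clearly higher. The chosen route closes ring A and makes C4 in one step.

**Alternative 3:** Ring B is cut at C8–C9; the monocyclic keto enoate A7 is closed to hydroxy ester A6.
- Forward key step: a divalent samarium reductant generates the C8 ketyl, which adds 6-exo to C9 of the enoate.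
- For: it installs the C8 carbinol with its methyl and sets C9 in one step, with the trans relation of the oxygen and the acetic ester arm expected from a chelated chair. On C8/C9 it is stronger than the chosen route, which needs methylenation and hydration.
- Against: the difficulty is moved into A7, which already needs the vicinal C5 and quaternary C10 centres on a monocycle. A6 ends at C12, so C13 and the rest of the chain must be added later with acyclic stereocontrol. A6 would readily lactonise, and the reductant is stoichiometric.
- Comparison: the chosen route takes C13 from the chiral pool and builds C10 catalytically.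

Key step: step 3

Assumptions: the antipode of the imidazolinium salt in step 2 is the one that gives the (S) configuration at the quaternary carbon; both antipodes are accessible. Centres that are destroyed later (epoxide in 11, C11 and C9 in 21 and 22) are drawn as the expected major isomer.

## Route

Step 1
Reactants: 1 5-bromo-2-methylpent-2-ene
Product: 2 (4-methylpent-3-en-1-yl)magnesium bromide
Conditions: Mg turnings, I2 (cat.), Et2O, reflux
Reagents that add atoms: magnesium, [Mg]
Why: Grignard formation from a primary homoallylic bromide; the trisubstituted alkene is inert and the ether solution is used directly.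

Step 2
Reactants: 2 (4-methylpent-3-en-1-yl)magnesium bromide; 3 3-methylcyclohex-2-en-1-one
Product: 5 (S)-3-methyl-3-(4-methylpent-3-en-1-yl)cyclohex-1-en-1-yl acetate, via bromomagnesium enolate 4 (not isolated)
Conditions: Cu(OTf)2 (3 mol %), chiral N-mesityl-N′-(2-hydroxyalkyl)imidazolinium hexafluorophosphate (4 mol %), Et2O, 0 °C; then Ac2O, 0 °C → rt
Reagents that add atoms: acetic anhydride, CC(=O)OC(C)=O
Why: Copper-catalysed asymmetric conjugate addition of a Grignard reagent to a β-substituted cyclohexenone; the alkoxide-tethered carbene–copper complex differentiates the enone faces and sets the quaternary carbon C10, and O-acetylation of the regiodefined magnesium enolate fixes the enol double bond at C5=C6.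

Step 3
Reactants: 5 (S)-3-methyl-3-(4-methylpent-3-en-1-yl)cyclohex-1-en-1-yl acetate
Product: 7 4,4,10-trimethyl-trans-decalin-6-one (5α-H), via cis-fused C5 epimer 6 (not isolated)
Conditions: SnCl4 (1.1 equiv), HCl (1.1 equiv, anhydrous), CH2Cl2, −78 → −20 °C; aq NaHCO3; then NaOMe, MeOH, 50 °C
Reagents that add atoms: none
Why: HCl, made strongly acidic by SnCl4, protonates C3 of the trisubstituted alkene in the Markovnikov sense and gives the tertiary cation at C4, in equilibrium with the tertiary chloride. C5 of the enol acetate attacks C4, which forms C4–C5 and ring A, and the acyloxy-stabilised cation at C6 loses its acetyl group to chloride so that the C6 ketone appears. The closest known reaction types are the Lewis-acid tertiary alkylation of enol esters and silyl enol ethers by tertiary cations, the SnCl4 cyclisation of unsaturated β-keto esters, and cation–olefin cyclisations ended by enol derivatives. Ring A closes as a six-membered ring through a chair-like transition state, 6-endo with respect to the C3=C4 alkene and with the enol double bond exocyclic to the new ring. The only new stereocentre is C5; the kinetic ring fusion is not relied on, because C5 is α to the C6 carbonyl and is equilibrated by methoxide to the trans fusion, with C10 as the controlling element (both ring A bonds equatorial on ring B). The step needs the proton to go to the alkene and not to C5 of the enol derivative; the acetyl cap lowers the basicity of the enol π bond to that of an ordinary alkene or below, while the dimethyl-substituted terminus gives the more stable tertiary cation. It also needs attack by C5 and not by C7 or oxygen, and only C5 can reach C4 through a six-membered transition state, the others needing eight-membered rings. One full equivalent of HCl is required, since the hydrogen that ends on C3 is not in the substrate and the acetyl group leaves as acetyl chloride.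

Step 4
Reactants: 7 4,4,10-trimethyl-trans-decalin-6-one (5α-H)
Product: 10 4,4,10-trimethyl-trans-decal-7-en-6-one, via lithium enolate 8 (not isolated), via trimethylsilyl enol ether 9 (not isolated)
Conditions: LiN(iPr)2, THF, −78 °C; Me3SiCl; then Pd(OAc)2 (1.05 equiv), MeCN, rt
Reagents that add atoms: none
Why: Saegusa–Ito oxidation; kinetic deprotonation occurs at the C7 methylene because C5 is a tertiary carbon between two quaternary centres, and palladation of the enol ether followed by β-hydride elimination from C8 gives the enone.

Step 5
Reactants: 10 4,4,10-trimethyl-trans-decal-7-en-6-one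
Product: 11 7α,8α-epoxy-4,4,10-trimethyl-trans-decalin-6-one
Conditions: H2O2 (30 % aq), NaOH, MeOH, 0 °C
Reagents that add atoms: hydrogen peroxide, OO
Why: Weitz–Scheffer nucleophilic epoxidation of the enone; hydroperoxide should add to C8 anti to the axial C10 methyl, but the epoxide configuration is of no consequence because the C8 centre is erased in step 7, and the basic medium keeps C5 at the trans fusion.

Step 6
Reactants: 11 7α,8α-epoxy-4,4,10-trimethyl-trans-decalin-6-one
Product: 13 4,4,10-trimethyl-trans-decal-6-en-8α-ol, via epoxy hydrazone 12 (not isolated)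
Conditions: N2H4·H2O, AcOH (cat.), MeOH, 0 °C → rt
Reagents that add atoms: none
Why: Wharton transposition; the hydrazone opens the epoxide to a vinyl diazene that loses N2, which moves the oxygen from C6 to C8 and leaves the C6=C7 alkene, the C8–O bond staying intact.

Step 7
Reactants: 13 4,4,10-trimethyl-trans-decal-6-en-8α-ol
Product: 14 4,4,10-trimethyl-trans-decal-6-en-8-one
Conditions: Dess–Martin periodinane, NaHCO3, CH2Cl2, rt
Reagents that add atoms: none
Why: Oxidation of a secondary allylic alcohol to the enone under buffered conditions; in 14 the C6=C7 alkene leaves C9 as the only α-position with hydrogens.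

Step 8
Reactants: 15 methyl hydrogen (R)-3-methylglutarate
Product: 17 (S)-4-methyltetrahydro-2H-pyran-2-one, via hydroxy acid 16 (not isolated)
Conditions: NaH (1.0 equiv), THF, 0 °C; LiBH4, THF, 50 °C; then 3 M HCl, rt
Reagents that add atoms: none
Why: LiBH4 reduces the ester but not the carboxylate salt, and acid then closes the δ-lactone; reducing the ester end makes the retained carboxyl carbon C15 and gives the 13S series from the (R) half-ester, the stereocentre itself being untouched.

Step 9
Reactants: 17 (S)-4-methyltetrahydro-2H-pyran-2-one
Product: 18 methyl (S)-5-hydroxy-3-methylpentanoate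
Conditions: MeOH, H2SO4 (cat.), rt; solid NaHCO3 before concentration
Reagents that add atoms: methanol, CO
Why: Acid-catalysed methanolysis of a δ-lactone; in methanol the open hydroxy ester is favoured, and neutralisation before evaporation prevents relactonisation.

Step 10
Reactants: 18 methyl (S)-5-hydroxy-3-methylpentanoate
Product: 19 methyl (S)-3-methyl-5-oxopentanoate
Conditions: Dess–Martin periodinane, NaHCO3, CH2Cl2, rt
Reagents that add atoms: none
Why: Oxidation of a primary alcohol to the aldehyde under neutral conditions; the stereocentre is β to both carbonyl groups and cannot epimerise.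

Step 11
Reactants: 14 4,4,10-trimethyl-trans-decal-6-en-8-one; 19 methyl (S)-3-methyl-5-oxopentanoate
Product: 21 methyl (13S)-11-hydroxy-8-oxo-17-norlabd-6-en-15-oate (epimer mixture at C11), via lithium dienolate 20 (not isolated)
Conditions: LiN(iPr)2, THF, −78 °C; then 19, −78 °C; AcOH quench at −78 °C
Reagents that add atoms: none
Why: Kinetic α′-deprotonation of the enone gives the cross-conjugated dienolate, whose aldol addition to the aldehyde forms C9–C11 at a neopentyl position where an SN2 alkylation would be slow; the new centres C9 and C11 are not controlled because C11 loses its oxygen and C9 is reset in step 13, and the cold quench avoids retro-aldol and lactonisation onto the C15 ester.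

Step 12
Reactants: 21 methyl (13S)-11-hydroxy-8-oxo-17-norlabd-6-en-15-oate
Product: 23 methyl (13S)-8-oxo-17-norlabda-6,9(11)-dien-15-oate, via C11 mesylate 22 (not isolated)
Conditions: MsCl, Et3N, CH2Cl2, 0 °C; then DBU, rt
Reagents that add atoms: none
Why: Mesylation and E1cB elimination; the α-hydrogen on C9 is the one removed, so the alkene forms at C9=C11 in conjugation with the C8 carbonyl.

Step 13
Reactants: 23 methyl (13S)-8-oxo-17-norlabda-6,9(11)-dien-15-oate
Product: 24 methyl (13S)-8-oxo-17-norlabdan-15-oate
Conditions: H2 (1 atm), Pd/C (10 %), EtOAc, rt
Reagents that add atoms: none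
Why: Heterogeneous hydrogenation of both conjugated alkenes; the axial C10 methyl shields the β face of the exocyclic alkene, so hydrogen should reach C9 from the α face and leave the chain equatorial (β), and the neutral medium does not epimerise C9.

Step 14
Reactants: 24 methyl (13S)-8-oxo-17-norlabdan-15-oate
Product: 25 methyl (13S)-labd-8(17)-en-15-oate
Conditions: Zn, CH2Br2, TiCl4, THF/CH2Cl2, 0 °C → rt
Reagents that add atoms: dibromomethane, BrCBr
Why: Lombardo methylenation; the non-basic zinc–titanium methylene reagent converts hindered, enolisable ketones without epimerising C9 and leaves the ester alone.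

Step 15
Reactants: 25 methyl (13S)-labd-8(17)-en-15-oate
Product: 27 methyl (13S)-8α-hydroxylabdan-15-oate, via organomercurial 26 (not isolated)
Conditions: Hg(OAc)2, THF/H2O, rt; then NaBH4, aq NaOH, 0 °C
Reagents that add atoms: water, O
Why: Oxymercuration–demercuration gives Markovnikov hydration of the 1,1-disubstituted alkene; water should attack C8 along the α (equatorial) direction because the β (axial) path is blocked by the syn-axial C10 methyl, which gives the 8α-alcohol with C17 axial.

Step 16
Reactants: 27 methyl (13S)-8α-hydroxylabdan-15-oate
Product: 28 (13S)-8α-hydroxylabdan-15-oic acid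
Conditions: LiOH, THF/MeOH/H2O, rt; then 1 M HCl to pH 3
Reagents that add atoms: lithium hydroxide, [Li+].[OH-]
Why: Saponification of an unhindered methyl ester; it is done before the acetylation so that no ester has to be cleaved beside the tertiary acetate.

Step 17
Reactants: 28 (13S)-8α-hydroxylabdan-15-oic acid
Product: 30 (13S)-8α-acetoxylabdan-15-oic acid, via mixed anhydride 29 (not isolated)
Conditions: Ac2O, DMAP, Et3N, CH2Cl2, 40 °C; then THF/H2O, NaHCO3, rt; citric acid
Reagents that add atoms: acetic anhydride, CC(=O)OC(C)=O
Why: Acylpyridinium-catalysed acetylation of the hindered tertiary alcohol under basic conditions that avoid ionisation at C8; the acid is converted to the mixed anhydride, which is hydrolysed selectively by aqueous bicarbonate, and C8 keeps its configuration since the C8–O bond is not broken.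

## Compound list

1 | 5-bromo-2-methylpent-2-ene | CC(C)=CCCBr | starting material
2 | (4-methylpent-3-en-1-yl)magnesium bromide | CC(C)=CCC[Mg]Br | intermediate
3 | 3-methylcyclohex-2-en-1-one | CC1=CC(=O)CCC1 | starting material
4 | bromomagnesium (S)-3-methyl-3-(4-methylpent-3-en-1-yl)cyclohex-1-en-1-olate | CC(C)=CCC[C@]1(C)CCCC(O[Mg]Br)=C1 | intermediate
5 | (S)-3-methyl-3-(4-methylpent-3-en-1-yl)cyclohex-1-en-1-yl acetate | CC(C)=CCC[C@]1(C)CCCC(OC(C)=O)=C1 | intermediate
6 | 4,4,10-trimethyl-cis-decalin-6-one (5β-H, 10β-CH3) | O=C1[C@@H]2C(C)(C)CCC[C@]2(C)CCC1 | intermediate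
7 | 4,4,10-trimethyl-trans-decalin-6-one (5α-H, 10β-CH3) | O=C1[C@H]2C(C)(C)CCC[C@]2(C)CCC1 | intermediate
8 | lithium enolate of 7 (C6=C7) | [Li]OC=1[C@H]2C(C)(C)CCC[C@]2(C)CCC=1 | intermediate
9 | 6-(trimethylsilyloxy)-4,4,10-trimethyl-trans-decal-6-ene | C[Si](C)(C)OC=1[C@H]2C(C)(C)CCC[C@]2(C)CCC=1 | intermediate
10 | 4,4,10-trimethyl-trans-decal-7-en-6-one | O=C1[C@H]2C(C)(C)CCC[C@]2(C)CC=C1 | intermediate
11 | 7α,8α-epoxy-4,4,10-trimethyl-trans-decalin-6-one | O=C1[C@H]2C(C)(C)CCC[C@]2(C)C[C@@H]3O[C@@H]31 | intermediate
12 | hydrazone of 11 | NN=C1[C@H]2C(C)(C)CCC[C@]2(C)C[C@@H]3O[C@@H]31 | intermediate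
13 | 4,4,10-trimethyl-trans-decal-6-en-8α-ol | O[C@@H]1C=C[C@H]2C(C)(C)CCC[C@]2(C)C1 | intermediate
14 | 4,4,10-trimethyl-trans-decal-6-en-8-one | O=C1C=C[C@H]2C(C)(C)CCC[C@]2(C)C1 | intermediate
15 | methyl hydrogen (R)-3-methylglutarate | COC(=O)C[C@H](C)CC(=O)O | starting material
16 | (S)-5-hydroxy-3-methylpentanoic acid | OCC[C@H](C)CC(=O)O | intermediate
17 | (S)-4-methyltetrahydro-2H-pyran-2-one | O=C1C[C@@H](C)CCO1 | intermediate
18 | methyl (S)-5-hydroxy-3-methylpentanoate | OCC[C@H](C)CC(=O)OC | intermediate
19 | methyl (S)-3-methyl-5-oxopentanoate | O=CC[C@H](C)CC(=O)OC | intermediate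
20 | lithium dienolate of 14 (C8=C9 and C6=C7) | [Li]OC=1C=C[C@H]2C(C)(C)CCC[C@]2(C)C=1 | intermediate
21 | methyl (13S)-11-hydroxy-8-oxo-17-norlabd-6-en-15-oate (9β-H expected, C11 epimers) | O=C1C=C[C@H]2C(C)(C)CCC[C@]2(C)[C@@H]1C(O)C[C@H](C)CC(=O)OC | intermediate
22 | C11 methanesulfonate of 21 | O=C1C=C[C@H]2C(C)(C)CCC[C@]2(C)[C@@H]1C(OS(C)(=O)=O)C[C@H](C)CC(=O)OC | intermediate
23 | methyl (13S)-8-oxo-17-norlabda-6,9(11)-dien-15-oate (C9=C11 geometry not fixed) | O=C1C=C[C@H]2C(C)(C)CCC[C@]2(C)C1=CC[C@H](C)CC(=O)OC | intermediate
24 | methyl (13S)-8-oxo-17-norlabdan-15-oate (5α-H, 9α-H, 10β-CH3) | O=C1CC[C@H]2C(C)(C)CCC[C@]2(C)[C@H]1CC[C@H](C)CC(=O)OC | intermediate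
25 | methyl (13S)-labd-8(17)-en-15-oate | C=C1CC[C@H]2C(C)(C)CCC[C@]2(C)[C@H]1CC[C@H](C)CC(=O)OC | intermediate
26 | methyl (13S)-17-(acetoxymercurio)-8α-hydroxylabdan-15-oate | O[C@]1(C[Hg]OC(C)=O)CC[C@H]2C(C)(C)CCC[C@]2(C)[C@H]1CC[C@H](C)CC(=O)OC | intermediate
27 | methyl (13S)-8α-hydroxylabdan-15-oate | O[C@]1(C)CC[C@H]2C(C)(C)CCC[C@]2(C)[C@H]1CC[C@H](C)CC(=O)OC | intermediate
28 | (13S)-8α-hydroxylabdan-15-oic acid | O[C@]1(C)CC[C@H]2C(C)(C)CCC[C@]2(C)[C@H]1CC[C@H](C)CC(=O)O | intermediate
29 | acetic (13S)-8α-acetoxylabdan-15-oic anhydride | CC(=O)O[C@]1(C)CC[C@H]2C(C)(C)CCC[C@]2(C)[C@H]1CC[C@H](C)CC(=O)OC(C)=O | intermediate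
30 | (13S)-8α-acetoxylabdan-15-oic acid | CC(=O)O[C@]1(C)CC[C@H]2C(C)(C)CCC[C@]2(C)[C@H]1CC[C@H](C)CC(=O)O | target

## Step count and least certain steps

Total step count: 17. Longest linear sequence: 14 steps (steps 1–7 and 11–17); steps 8–10 make the side-chain aldehyde.

**Step 3 (key step).** The most likely failure is protonation of the enol acetate at C5 in competition with the alkene. That releases the uncyclised ketone and opens a Prins-type addition of the alkene to C6. The second concern is slow or incomplete epimerisation at the very hindered C5; this centre stays epimerisable in 10 and 11, so it can be corrected later.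

Fallback (no protic acid): it sets out from 1 and 3 and returns at 7. Markovnikov addition of methanol to 1 (Hg(OAc)2, MeOH; then NaBH4) gives 5-bromo-2-methoxy-2-methylpentane F1. Its Grignard reagent, (4-methoxy-4-methylpentyl)magnesium bromide F2, is added to 3 under the copper–carbene catalysis of step 2. The bromomagnesium enolate F3 is silylated with Me3SiCl to the trimethylsilyl enol ether of 3-(4-methoxy-4-methylpentyl)-3-methylcyclohexanone F4 (C5=C6, quaternary carbon as in 5). TiCl4 in CH2Cl2 at −78 °C ionises the tertiary methyl ether, and the silyl enol ether captures the C4 cation at C5 (Lewis-acid tertiary alkylation of a silyl enol ether). The same methoxide equilibration then gives 7.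

**Step 2.** Enantioselectivity may erode with the longer, unsaturated Grignard reagent, and part of the magnesium enolate may be acetylated on carbon.

Fallback (roles of the two alkyl groups reversed): it sets out from 2 and returns at 5. Reagent 2 is added to commercial 3-ethoxycyclohex-2-en-1-one. The adduct, 3-ethoxy-1-(4-methylpent-3-en-1-yl)cyclohex-2-en-1-ol F5, is hydrolysed with dilute HCl (Stork–Danheiser sequence) to 3-(4-methylpent-3-en-1-yl)cyclohex-2-en-1-one F6. Conjugate addition of Me3Al, catalysed by copper thiophene-2-carboxylate (monovalent copper) and a chiral phosphoramidite, installs the methyl group. The dimethylaluminium enolate F7 is acetylated with Ac2O to give 5.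

**Step 6.** Hydrazone formation at C6 may be slow, because the carbonyl sits between C5 and the C4 methyls. Hydrazine could then open the epoxide or reduce the carbonyl.

Fallback (radical fragmentation): it sets out from 11 and returns at 13. Reduction with NaBH4 and CeCl3·7H2O in MeOH gives the epoxy alcohol 7α,8α-epoxy-4,4,10-trimethyl-trans-decalin-6-ol F8. 1,1′-Thiocarbonyldiimidazole converts it to the O-thiocarbonylimidazolide F9. Bu3SnH with AIBN in toluene at 90 °C generates the C6 radical, which opens the epoxide to the C6=C7 alkene and the C8 alkoxy radical, giving 13.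

**Step 11.** The congested aldolate may revert (retro-aldol) or lactonise onto the C15 ester on warming, and the enolisable aldehyde may be deprotonated by the dienolate.

Fallback (Lewis-acid Mukaiyama addition): it sets out from 14 and returns at 21. The dienolate 20 is trapped with Me3SiCl as 8-(trimethylsilyloxy)-4,4,10-trimethyl-trans-decala-6,8-diene F10, which is added to 19 with TiCl4 in CH2Cl2 at −78 °C to give 21 irreversibly.

**Step 15.** Facial selectivity in the attack of water at C8 may be poor, giving some of the 8-epimer.

Fallback (epoxide route): it sets out from 25 and returns at 28. Saponification with LiOH gives (13S)-labd-8(17)-en-15-oic acid F11. mCPBA with NaHCO3 epoxidises the exocyclic alkene from the open α face to (13S)-8α,17-epoxylabdan-15-oic acid F12. LiEt3BH, which does not reduce the carboxylate, opens the epoxide at the primary C17 and gives 28.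

**Step 17.** Acylation of the tertiary alcohol may be sluggish, and forcing it may cause loss of acetic acid to the alkenes; hydrolysis of the mixed anhydride may be incomplete.

Fallback (reversed order of the last two operations): it sets out from 27 and returns at 30. Acetylation with AcCl and N,N-dimethylaniline gives methyl (13S)-8α-acetoxylabdan-15-oate F13. The methyl ester is then cleaved with Me3SnOH in 1,2-dichloroethane at 80 °C, which spares the hindered tertiary acetate, to give 30.

## Further compounds

F1 | step 3 | 5-bromo-2-methoxy-2-methylpentane | COC(C)(C)CCCBr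
F2 | step 3 | (4-methoxy-4-methylpentyl)magnesium bromide | COC(C)(C)CCC[Mg]Br
F3 | step 3 | bromomagnesium enolate of 3-(4-methoxy-4-methylpentyl)-3-methylcyclohexanone (C5=C6) | COC(C)(C)CCC[C@]1(C)CCCC(O[Mg]Br)=C1
F4 | step 3 | trimethylsilyl enol ether of 3-(4-methoxy-4-methylpentyl)-3-methylcyclohexanone (C5=C6) | COC(C)(C)CCC[C@]1(C)CCCC(O[Si](C)(C)C)=C1
F5 | step 2 | 3-ethoxy-1-(4-methylpent-3-en-1-yl)cyclohex-2-en-1-ol | CCOC1=CC(O)(CCC=C(C)C)CCC1
F6 | step 2 | 3-(4-methylpent-3-en-1-yl)cyclohex-2-en-1-one | CC(C)=CCCC1=CC(=O)CCC1
F7 | step 2 | dimethylaluminium (S)-3-methyl-3-(4-methylpent-3-en-1-yl)cyclohex-1-en-1-olate | CC(C)=CCC[C@]1(C)CCCC(O[Al](C)C)=C1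
F8 | step 6 | 7α,8α-epoxy-4,4,10-trimethyl-trans-decalin-6-ol (C6 epimers) | OC1[C@H]2C(C)(C)CCC[C@]2(C)C[C@@H]3O[C@@H]31
F9 | step 6 | O-(7α,8α-epoxy-4,4,10-trimethyl-trans-decalin-6-yl) imidazole-1-carbothioate | S=C(n1ccnc1)OC1[C@H]2C(C)(C)CCC[C@]2(C)C[C@@H]3O[C@@H]31
F10 | step 11 | 8-(trimethylsilyloxy)-4,4,10-trimethyl-trans-decala-6,8-diene | C[Si](C)(C)OC=1C=C[C@H]2C(C)(C)CCC[C@]2(C)C=1
F11 | step 15 | (13S)-labd-8(17)-en-15-oic acid | C=C1CC[C@H]2C(C)(C)CCC[C@]2(C)[C@H]1CC[C@H](C)CC(=O)O
F12 | step 15 | (13S)-8α,17-epoxylabdan-15-oic acid | C1O[C@@]12CC[C@H]3C(C)(C)CCC[C@]3(C)[C@H]2CC[C@H](C)CC(=O)O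
F13 | step 17 | methyl (13S)-8α-acetoxylabdan-15-oate | CC(=O)O[C@]1(C)CC[C@H]2C(C)(C)CCC[C@]2(C)[C@H]1CC[C@H](C)CC(=O)OC
A1 | alternative 1 | methyl (13S)-8-oxo-17-norlabd-2-en-15-oate | O=C1CC[C@H]2C(C)(C)C=CC[C@]2(C)[C@H]1CC[C@H](C)CC(=O)OC
A2 | alternative 1 | 6,6-dimethylbicyclo[3.1.1]heptan-2-one with methyl and (Z)-3-(trimethylsilyl)prop-2-enyl on C4 and the (S)-5-methoxy-3-methyl-5-oxopentyl chain on C3 | O=C1[C@@H]2C[C@@H](C2(C)C)[C@](C)(C/C=C\[Si](C)(C)C)[C@H]1CC[C@H](C)CC(=O)OC
A3 | alternative 2 | 1-methyl-4-(triisopropylsilyloxy)cyclohex-3-ene-1-carbaldehyde with the (S)-5-(tert-butyldimethylsilyloxy)-3-methylpentyl chain on C6 | O=C[C@@]1(C)CC=C(O[Si](C(C)C)(C(C)C)C(C)C)C[C@@H]1CC[C@H](C)CCO[Si](C)(C)C(C)(C)C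
A4 | alternative 2 | (2E,6S)-8-(tert-butyldimethylsilyloxy)-2,6-dimethyloct-2-enal | O=C/C(C)=C/CC[C@H](C)CCO[Si](C)(C)C(C)(C)C
A5 | alternative 2 | 2-(triisopropylsilyloxy)buta-1,3-diene | C=CC(=C)O[Si](C(C)C)(C(C)C)C(C)C
A6 | alternative 3 | methyl 8α-hydroxy-13,14,15,16-tetranorlabdan-12-oate | O[C@]1(C)CC[C@H]2C(C)(C)CCC[C@]2(C)[C@H]1CC(=O)OC
A7 | alternative 3 | methyl (E)-3-[1,3,3-trimethyl-2-(3-oxobutyl)cyclohexyl]prop-2-enoate (5α-H, 10β-CH3) | CC(=O)CC[C@H]1C(C)(C)CCC[C@]1(C)/C=C/C(=O)OC
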